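Numbering is prostanoid (C1 ester carbon, ring C8–C12, C20 chain end). The retrosynthesis cuts C5=C6 (lactol Wittig), then the C12–O bond, then C7–C8 ([3,3] shift from O11), and finally opens the ring to a 2-furylcarbinol.
Enabling feature: O12 is cis to C7 on ring C8–C12 and 1,4 to C6 (O12–C12–C8–C7–C6), so with C6 as a carboxyl carbon the C12–O bond is the ring bond of a γ-lactone cis-fused to the cyclopentane, reachable by iodolactonisation across C11=C12.
Forward order: furan → cyclopentenone ring already carrying C13–C20 → C6/C7 by Johnson–Claisen → lactone ring by iodolactonisation → O7 → C1–C5 by Wittig → chloro enone from an epoxy ketone as the last event.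
Stereochemistry: a lipase-resolved carbinol at C9 steers hydride to C11, O11 hands C7 to C8 suprafacially, C8 fixes C12 through the tether, and the convex face of the bicyclic lactone fixes C7; C9 itself ends as the ketone.
C9 carries its oxygen from the furan stage, so no allylic C–H oxidation is needed beside the alkyne; the alkyne masks C14=C15 until the ring alkene has been epoxidised.
Key step: step 9

Assumption: the lipase acylates the (R)-enantiomer of 7 faster, as is usual for 4-hydroxycyclopent-2-enones, so the recovered alcohol is (S)-8.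

Step 1
Reactants: 1 furfural; 2 3-bromoprop-1-yne
Product: 3 (±)-1-(furan-2-yl)but-3-yn-1-ol
Conditions: Zn, THF, 0 °C → rt; aq. NH4Cl
Reagents that add atoms: none
Why: In this Barbier propargylation the allenylzinc bromide formed from Zn and 2 adds to the aldehyde through its γ-carbon, which should give the homopropargylic alcohol.

Step 2
Reactants: 3 (±)-1-(furan-2-yl)but-3-yn-1-ol; 4 1-iodopentane
Product: 5 (±)-1-(furan-2-yl)non-3-yn-1-ol
Conditions: n-BuLi (2.1 equiv), THF, −78 °C; then 4, DMPU, −78 °C → rt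
Reagents that add atoms: none
Why: Alkylation of the alkoxide–acetylide dianion should occur only at the acetylide carbon, installing C16–C20 by SN2 displacement of iodide.

Step 3
Reactants: 5 (±)-1-(furan-2-yl)non-3-yn-1-ol
Product: 7 (±)-4-hydroxy-2-(oct-2-yn-1-yl)cyclopent-2-en-1-one, via trans-4-hydroxy-5-(oct-2-yn-1-yl)cyclopent-2-en-1-one 6 (not isolated)
Conditions: ZnCl2, 1,4-dioxane–H2O, reflux; then aq. phosphate buffer to pH 8, 60 °C
Reagents that add atoms: water, O
Why: In the Piancatelli rearrangement, ionisation of the furylcarbinol, attack of water at C5 of the furan and conrotatory 4π closure of the pentadienyl cation should give trans enone 6, which at pH 8 should shift by hydration and β-elimination to the more stable 2-alkyl enone 7.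

Step 4
Reactants: 7 (±)-4-hydroxy-2-(oct-2-yn-1-yl)cyclopent-2-en-1-one
Product: 8 (4S)-4-hydroxy-2-(oct-2-yn-1-yl)cyclopent-2-en-1-one
Conditions: Burkholderia cepacia lipase (immobilised), vinyl acetate, t-BuOMe, 30 °C, stopped just past half conversion
Reagents that add atoms: none
Why: Enzymatic kinetic resolution by transesterification should acetylate the (R)-alcohol and leave (S)-8, whose carbinol centre (C9) is the source of all later stereocentres.

Step 5
Reactants: 8 (4S)-4-hydroxy-2-(oct-2-yn-1-yl)cyclopent-2-en-1-one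
Product: 9 (4S)-4-[(tert-butyldimethylsilyl)oxy]-2-(oct-2-yn-1-yl)cyclopent-2-en-1-one
Conditions: TBSCl, imidazole, DMF, 0 °C → rt
Reagents that add atoms: tert-butyldimethylsilyl chloride, CC(C)(C)[Si](C)(C)Cl
Why: This is a standard silylation of a secondary alcohol, and imidazole is too weak a base to cause β-elimination of the 4-oxygen.

Step 6
Reactants: 9 (4S)-4-[(tert-butyldimethylsilyl)oxy]-2-(oct-2-yn-1-yl)cyclopent-2-en-1-one
Product: 10 (1R,4S)-4-[(tert-butyldimethylsilyl)oxy]-2-(oct-2-yn-1-yl)cyclopent-2-en-1-ol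
Conditions: NaBH4, CeCl3·7H2O, MeOH, −78 °C
Reagents that add atoms: none
Why: In this Luche reduction hydride adds 1,2 from the face opposite the silyloxy group, which should set C11 cis to O9; the minor trans alcohol is removed by chromatography because it would feed the enantiomeric series.

Step 7
Reactants: 10 (1R,4S)-4-[(tert-butyldimethylsilyl)oxy]-2-(oct-2-yn-1-yl)cyclopent-2-en-1-ol; 11 triethyl orthoacetate
Product: 13 ethyl 2-[(1R,5S)-5-[(tert-butyldimethylsilyl)oxy]-2-(oct-2-yn-1-yl)cyclopent-2-en-1-yl]acetate, via ketene acetal 12 (not isolated)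
Conditions: EtCO2H (cat.), 140 °C, EtOH distilled off
Reagents that add atoms: none
Why: In the Johnson–Claisen rearrangement, ketene acetal 12 undergoes a [3,3] shift that delivers C7 to C8 on the face O11 occupied (suprafacial 1,3-chirality transfer), which sets C8 and moves the alkene to C11=C12.

Step 8
Reactants: 13 ethyl 2-[(1R,5S)-5-[(tert-butyldimethylsilyl)oxy]-2-(oct-2-yn-1-yl)cyclopent-2-en-1-yl]acetate
Product: 14 2-[(1R,5S)-5-[(tert-butyldimethylsilyl)oxy]-2-(oct-2-yn-1-yl)cyclopent-2-en-1-yl]acetic acid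
Conditions: LiOH, THF–MeOH–H2O, rt; dilute HCl to pH 4 at 0 °C
Reagents that add atoms: lithium hydroxide, [Li+].[OH-]
Why: Saponification of an unhindered ethyl ester should leave the silyl ether and the skipped enyne untouched at room temperature.

Step 9
Reactants: 14 2-[(1R,5S)-5-[(tert-butyldimethylsilyl)oxy]-2-(oct-2-yn-1-yl)cyclopent-2-en-1-yl]acetic acid
Product: 15 (3aS,4S,6S,6aS)-4-[(tert-butyldimethylsilyl)oxy]-6-iodo-6a-(oct-2-yn-1-yl)hexahydro-2H-cyclopenta[b]furan-2-one (the cis-fused 6-silyloxy-8-iodo-1-octynyl-2-oxabicyclo[3.3.0]octan-3-one, iodine trans to the ring oxygen)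
Conditions: I2, NaHCO3, MeCN–H2O, 0 °C, dark
Reagents that add atoms: iodine, [I][I]
Why: This is an iodolactonisation of a γ,δ-unsaturated acid, closest in type to the cis-fused iodolactones obtained from cyclopent-2-enylacetic acids: I2 forms an iodonium ion reversibly on the face of C11=C12 opposite the CH2CO2− arm and the carboxylate opens it at C12 by anti addition. The γ-lactone ring (O–C12–C8–C7–C6) closes in the 5-exo-trig mode. C12 is controlled by C8, because a two-atom tether can reach C12 only from the face it already occupies and the ring fusion must therefore be cis; C11 follows from anti addition, with iodine trans to the lactone oxygen. Regioselectivity for C12 over C11 is needed and is secured by ring size (5-exo against a bridged 6-endo δ-lactone) and by the better stabilised tertiary centre at C12. Chemoselectivity for the ring alkene over the alkyne is needed and is secured by the higher nucleophilicity of the trisubstituted alkene and by the lack of any internal nucleophile within reach of the alkyne, while NaHCO3 at 0 °C keeps the closure under kinetic control.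

Step 10
Reactants: 15 iodolactone
Product: 16 (3aS,4S,6aR)-4-[(tert-butyldimethylsilyl)oxy]-6a-(oct-2-yn-1-yl)-3,3a,4,6a-tetrahydro-2H-cyclopenta[b]furan-2-one
Conditions: DBU, toluene, 80 °C
Reagents that add atoms: none
Why: In this E2 dehydroiodination only H10 can be antiperiplanar to the C11–I bond (C12 bears no hydrogen), so the C10=C11 alkene should form and the lactone should survive.

Step 11
Reactants: 16 alkene lactone
Product: 17 (3R,3aS,4S,6aR)-4-[(tert-butyldimethylsilyl)oxy]-3-hydroxy-6a-(oct-2-yn-1-yl)-3,3a,4,6a-tetrahydro-2H-cyclopenta[b]furan-2-one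
Conditions: KN(SiMe3)2, THF, −78 °C; then 2-(phenylsulfonyl)-3-phenyloxaziridine, −78 °C; AcOH quench
Reagents that add atoms: 2-(phenylsulfonyl)-3-phenyloxaziridine, O=S(=O)(c1ccccc1)N1OC1c1ccccc1
Why: In this enolate hydroxylation with an N-sulfonyloxaziridine the potassium enolate of the cis-fused lactone should be oxidised on its convex face, anti to the C8–C9 bond and the endo silyloxy group, which sets C7 (7S in the target).

Step 12
Reactants: 17 hydroxy lactone
Product: 18 (3R,3aS,4S,6aR)-4-[(tert-butyldimethylsilyl)oxy]-6a-(oct-2-yn-1-yl)-3,3a,4,6a-tetrahydro-2H-cyclopenta[b]furan-2,3-diol (lactol, both anomers)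
Conditions: i-Bu2AlH (3 equiv), CH2Cl2, −78 °C; aq. potassium sodium tartrate
Reagents that add atoms: none
Why: In this partial reduction of a γ-lactone the aluminium hemiacetal is stable at −78 °C and should give the lactol on work-up, one equivalent of hydride being consumed by the free hydroxyl.

Step 13
Reactants: 18 lactol; 19 (4-carboxybutyl)triphenylphosphonium bromide
Product: 21 (5Z,7S,8S,9S,12R)-9-[(tert-butyldimethylsilyl)oxy]-7,12-dihydroxyprosta-5,10-dien-14-ynoic acid, via phosphorus ylide 20 (not isolated)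
Conditions: 19, KOt-Bu, THF, 0 °C; then 18, 0 °C → rt; dilute HCl to pH 4
Reagents that add atoms: none
Why: In this Wittig olefination of a lactol, the salt-free unstabilised ylide reacts with the open hydroxy aldehyde through a kinetically formed cis-oxaphosphetane to give the 5Z alkene and free O12, and the C7 alkoxide beside the aldehyde disfavours α-deprotonation.

Step 14
Reactants: 21 dihydroxy acid
Product: 22 methyl (5Z,7S,8S,9S,12R)-9-[(tert-butyldimethylsilyl)oxy]-7,12-dihydroxyprosta-5,10-dien-14-ynoate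
Conditions: Me3SiCHN2, MeOH–toluene, 0 °C
Reagents that add atoms: trimethylsilyldiazomethane, C[Si](C)(C)C=[N+]=[N-]
Why: Esterification of the carboxylic acid with a diazoalkane proceeds under neutral conditions and should not methylate the alcohols.

Step 15
Reactants: 22 dihydroxy ester
Product: 23 methyl (5Z,7S,8S,9S,12R)-7-acetoxy-9-[(tert-butyldimethylsilyl)oxy]-12-hydroxyprosta-5,10-dien-14-ynoate
Conditions: Ac2O, pyridine, DMAP (cat.), CH2Cl2, 0 °C
Reagents that add atoms: acetic anhydride, CC(=O)OC(C)=O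
Why: Acylation should occur selectively at the secondary C7 hydroxyl, the tertiary C12 hydroxyl being too hindered under these conditions.

Step 16
Reactants: 23 acetate
Product: 24 methyl (5Z,7S,8R,9S,12R)-7-acetoxy-9,12-dihydroxyprosta-5,10-dien-14-ynoate
Conditions: HF·pyridine, pyridine, THF, 0 °C → rt
Reagents that add atoms: none
Why: Fluoride-mediated desilylation under weakly acidic conditions should leave the acetate (no base, no acyl migration) and the tertiary allylic alcohol intact.

Step 17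
Reactants: 24 allylic diol
Product: 25 methyl (5Z,7S,8R,9R,10R,11R,12S)-7-acetoxy-10,11-epoxy-9,12-dihydroxyprost-5-en-14-ynoate
Conditions: VO(acac)2 (cat.), t-BuOOH, CH2Cl2, 0 °C
Reagents that add atoms: tert-butyl hydroperoxide, CC(C)(C)OO
Why: In this hydroxyl-directed epoxidation the vanadium alkylperoxide bound to the cis-disposed O9 and O12 should deliver oxygen to C10=C11 from their face only, while the C5=C6 alkene (no free allylic hydroxyl) and the alkyne do not react.

Step 18
Reactants: 25 epoxy diol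
Product: 26 methyl (5Z,7S,8R,9R,10R,11R,12S,14Z)-7-acetoxy-10,11-epoxy-9,12-dihydroxyprosta-5,14-dienoate
Conditions: H2 (1 atm), Pd on CaCO3 poisoned with Pb(OAc)2, quinoline, EtOAc, rt
Reagents that add atoms: none
Why: Partial hydrogenation of the alkyne by syn addition of H2 on poisoned palladium should give the 14Z alkene without reducing the isolated C5=C6 alkene or the epoxide.

Step 19
Reactants: 26 epoxy diol
Product: 27 methyl (5Z,7S,8R,10S,11R,12S,14Z)-7-acetoxy-10,11-epoxy-12-hydroxy-9-oxoprosta-5,14-dienoate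
Conditions: 1,1,1-triacetoxy-1,1-dihydro-1,2-benziodoxol-3(1H)-one (DMP), NaHCO3, CH2Cl2, 0 °C → rt
Reagents that add atoms: none
Why: Oxidation of the secondary C9 alcohol with a hypervalent iodine reagent under neutral conditions should give the α,β-epoxy ketone without touching the tertiary alcohol and without base that could eliminate the β-acetoxy group.

Step 20
Reactants: 27 epoxy ketone
Product: 29 punaglandin 8, via chlorohydrin 28 (not isolated)
Conditions: HCl (1 M in Et2O), CH2Cl2, 0 °C → rt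
Reagents that add atoms: hydrogen chloride, Cl
Why: In this conversion of an α,β-epoxy ketone into an α-chloro enone, chloride opens the protonated epoxide at C10 (SN2 at the carbon α to the carbonyl) and β-hydroxy ketone 28 dehydrates through its enol, as is known for epoxides of 4-hydroxy-4-alkylcyclopentenones carrying a free tertiary hydroxyl; no stereocentre is created.

Compound list
1 | furfural (furan-2-carbaldehyde) | O=Cc1ccco1 | starting material
2 | 3-bromoprop-1-yne (propargyl bromide) | BrCC#C | starting material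
3 | (±)-1-(furan-2-yl)but-3-yn-1-ol | OC(CC#C)c1ccco1 | intermediate
4 | 1-iodopentane | CCCCCI | starting material
5 | (±)-1-(furan-2-yl)non-3-yn-1-ol | CCCCCC#CCC(O)c1ccco1 | intermediate
6 | (±)-trans-4-hydroxy-5-(oct-2-yn-1-yl)cyclopent-2-en-1-one, racemic, (4R,5S) enantiomer drawn | O=C1C=C[C@@H](O)[C@@H]1CC#CCCCCC | intermediate (not isolated)
7 | (±)-4-hydroxy-2-(oct-2-yn-1-yl)cyclopent-2-en-1-one | CCCCCC#CCC1=CC(O)CC1=O | intermediate
8 | (4S)-4-hydroxy-2-(oct-2-yn-1-yl)cyclopent-2-en-1-one | CCCCCC#CCC1=C[C@@H](O)CC1=O | intermediate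
9 | (4S)-4-[(tert-butyldimethylsilyl)oxy]-2-(oct-2-yn-1-yl)cyclopent-2-en-1-one | CCCCCC#CCC1=C[C@@H](O[Si](C)(C)C(C)(C)C)CC1=O | intermediate
10 | (1R,4S)-4-[(tert-butyldimethylsilyl)oxy]-2-(oct-2-yn-1-yl)cyclopent-2-en-1-ol (cis) | CCCCCC#CCC1=C[C@@H](O[Si](C)(C)C(C)(C)C)C[C@H]1O | intermediate
11 | triethyl orthoacetate (1,1,1-triethoxyethane) | CCOC(C)(OCC)OCC | starting material
12 | tert-butyl{[(1S,4R)-4-[(1-ethoxyethenyl)oxy]-3-(oct-2-yn-1-yl)cyclopent-2-en-1-yl]oxy}dimethylsilane (ketene acetal) | CCCCCC#CCC1=C[C@@H](O[Si](C)(C)C(C)(C)C)C[C@H]1OC(=C)OCC | intermediate (not isolated)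
13 | ethyl 2-[(1R,5S)-5-[(tert-butyldimethylsilyl)oxy]-2-(oct-2-yn-1-yl)cyclopent-2-en-1-yl]acetate | CCCCCC#CCC1=CC[C@H](O[Si](C)(C)C(C)(C)C)[C@@H]1CC(=O)OCC | intermediate
14 | 2-[(1R,5S)-5-[(tert-butyldimethylsilyl)oxy]-2-(oct-2-yn-1-yl)cyclopent-2-en-1-yl]acetic acid | CCCCCC#CCC1=CC[C@H](O[Si](C)(C)C(C)(C)C)[C@@H]1CC(=O)O | intermediate (key-step precursor)
15 | (3aS,4S,6S,6aS)-4-[(tert-butyldimethylsilyl)oxy]-6-iodo-6a-(oct-2-yn-1-yl)hexahydro-2H-cyclopenta[b]furan-2-one | CCCCCC#CC[C@@]1(OC(=O)C2)[C@@H](I)C[C@H](O[Si](C)(C)C(C)(C)C)[C@@H]12 | intermediate (key-step product)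
16 | (3aS,4S,6aR)-4-[(tert-butyldimethylsilyl)oxy]-6a-(oct-2-yn-1-yl)-3,3a,4,6a-tetrahydro-2H-cyclopenta[b]furan-2-one | CCCCCC#CC[C@@]1(OC(=O)C2)C=C[C@H](O[Si](C)(C)C(C)(C)C)[C@@H]12 | intermediate
17 | (3R,3aS,4S,6aR)-4-[(tert-butyldimethylsilyl)oxy]-3-hydroxy-6a-(oct-2-yn-1-yl)-3,3a,4,6a-tetrahydro-2H-cyclopenta[b]furan-2-one | CCCCCC#CC[C@@]1(OC(=O)[C@@H]2O)C=C[C@H](O[Si](C)(C)C(C)(C)C)[C@@H]12 | intermediate
18 | (3R,3aS,4S,6aR)-4-[(tert-butyldimethylsilyl)oxy]-6a-(oct-2-yn-1-yl)-3,3a,4,6a-tetrahydro-2H-cyclopenta[b]furan-2,3-diol (anomeric mixture) | CCCCCC#CC[C@@]1(OC(O)[C@@H]2O)C=C[C@H](O[Si](C)(C)C(C)(C)C)[C@@H]12 | intermediate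
19 | (4-carboxybutyl)triphenylphosphonium bromide | [Br-].OC(=O)CCCC[P+](c1ccccc1)(c1ccccc1)c1ccccc1 | starting material
20 | potassium 5-(triphenyl-λ5-phosphanylidene)pentanoate (ylide) | [K+].[O-]C(=O)CCCC=P(c1ccccc1)(c1ccccc1)c1ccccc1 | intermediate (not isolated)
21 | (5Z,7S,8S,9S,12R)-9-[(tert-butyldimethylsilyl)oxy]-7,12-dihydroxyprosta-5,10-dien-14-ynoic acid | CCCCCC#CC[C@@]1(O)C=C[C@H](O[Si](C)(C)C(C)(C)C)[C@@H]1[C@H](/C=C\CCCC(=O)O)O | intermediate
22 | methyl (5Z,7S,8S,9S,12R)-9-[(tert-butyldimethylsilyl)oxy]-7,12-dihydroxyprosta-5,10-dien-14-ynoate | CCCCCC#CC[C@@]1(O)C=C[C@H](O[Si](C)(C)C(C)(C)C)[C@@H]1[C@H](/C=C\CCCC(=O)OC)O | intermediate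
23 | methyl (5Z,7S,8S,9S,12R)-7-acetoxy-9-[(tert-butyldimethylsilyl)oxy]-12-hydroxyprosta-5,10-dien-14-ynoate | CCCCCC#CC[C@@]1(O)C=C[C@H](O[Si](C)(C)C(C)(C)C)[C@@H]1[C@H](/C=C\CCCC(=O)OC)OC(C)=O | intermediate
24 | methyl (5Z,7S,8R,9S,12R)-7-acetoxy-9,12-dihydroxyprosta-5,10-dien-14-ynoate | CCCCCC#CC[C@@]1(O)C=C[C@H](O)[C@@H]1[C@H](/C=C\CCCC(=O)OC)OC(C)=O | intermediate
25 | methyl (5Z,7S,8R,9R,10R,11R,12S)-7-acetoxy-10,11-epoxy-9,12-dihydroxyprost-5-en-14-ynoate (epoxide cis to both hydroxyls) | CCCCCC#CC[C@@]1(O)[C@@H]2O[C@@H]2[C@H](O)[C@@H]1[C@H](/C=C\CCCC(=O)OC)OC(C)=O | intermediate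
26 | methyl (5Z,7S,8R,9R,10R,11R,12S,14Z)-7-acetoxy-10,11-epoxy-9,12-dihydroxyprosta-5,14-dienoate | CCCCC/C=C\C[C@@]1(O)[C@@H]2O[C@@H]2[C@H](O)[C@@H]1[C@H](/C=C\CCCC(=O)OC)OC(C)=O | intermediate
27 | methyl (5Z,7S,8R,10S,11R,12S,14Z)-7-acetoxy-10,11-epoxy-12-hydroxy-9-oxoprosta-5,14-dienoate | CCCCC/C=C\C[C@@]1(O)[C@@H]2O[C@@H]2C(=O)[C@@H]1[C@H](/C=C\CCCC(=O)OC)OC(C)=O | intermediate
28 | methyl (5Z,7S,8R,10R,11S,12S,14Z)-7-acetoxy-10-chloro-11,12-dihydroxy-9-oxoprosta-5,14-dienoate | CCCCC/C=C\C[C@@]1(O)[C@H](O)[C@@H](Cl)C(=O)[C@@H]1[C@H](/C=C\CCCC(=O)OC)OC(C)=O | intermediate (not isolated)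
29 | punaglandin 8, methyl (5Z,7S,8R,12S,14Z)-7-acetoxy-10-chloro-12-hydroxy-9-oxoprosta-5,10,14-trienoate | CCCCC/C=C\C[C@@]1(O)C=C(Cl)C(=O)[C@@H]1[C@H](/C=C\CCCC(=O)OC)OC(C)=O | target

Total step count: 20. Longest linear sequence: 20 steps (furfural 1 to punaglandin 8 29). The resolution in step 4 can pass on at most half of the material.

Steps most likely to fail

1. Step 20. Under acid, loss of acetic acid across C7–C8 through the C8 enol may compete with the wanted dehydration of the chlorohydrin. The fallback sets out from 22 and comes back at 29: O7 is carried as a silyl ether through the acid step and the acetate is put on last. Compound 22 would be silylated at O7 with TBDPSCl and imidazole to the 7-O-tert-butyldiphenylsilyl ether F1. PPTS in MeOH would then remove only the allylic TBS group to give the 9-alcohol F2. VO(acac)2 and t-BuOOH would give the epoxy alcohol F3, semi-hydrogenation on poisoned Pd the 14Z alkene F4, DMP the epoxy ketone F5, and HCl the chloro enone F6, which has no leaving group at C7. HF·pyridine would free O7 to give 7-deacetylpunaglandin 8 F7, and Ac2O in pyridine at 0 °C without DMAP would acetylate it to 29.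

2. Step 13. The unprotected α-hydroxy aldehyde may epimerise at C7, or the silyl group may migrate from O9 to the C7 alkoxide, under the basic ylide conditions. The fallback sets out from 17 and comes back at 22: the olefination is run on an α-silyloxy lactol. Lactone 17 would be silylated with Et3SiCl and imidazole to the 7-O-triethylsilyl lactone F8 and reduced with i-Bu2AlH to the silyloxy lactol F9. Olefination with ylide 20 would give the 7-O-triethylsilyl acid F10 and Me3SiCHN2 its methyl ester F11. PPTS in MeOH would then cleave the triethylsilyl ether selectively to return 22.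

3. Step 7. The rearrangement may be slow next to the cis silyloxy group, with thermal elimination at 140 °C taking over. The fallback sets out from 10 and comes back at 14, replacing steps 7 and 8 by an Ireland–Claisen rearrangement. Alcohol 10 would be acetylated (Ac2O, pyridine, DMAP) to the allylic acetate F12. LiN(i-Pr)2 and Me3SiCl in THF at −78 °C would give the silyl ketene acetal F13, which on warming to 50 °C should rearrange with the same suprafacial transfer to the trimethylsilyl ester F14. Aqueous work-up would give acid 14 directly.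

Further compounds
F1 | step 20 | 7-O-(tert-butyldiphenylsilyl) ether of 22 | CCCCCC#CC[C@@]1(O)C=C[C@H](O[Si](C)(C)C(C)(C)C)[C@@H]1[C@H](/C=C\CCCC(=O)OC)O[Si](c1ccccc1)(c1ccccc1)C(C)(C)C
F2 | step 20 | 9-alcohol from F1 (7-O-TBDPS, 9,12-diol, 14-yne) | CCCCCC#CC[C@@]1(O)C=C[C@H](O)[C@@H]1[C@H](/C=C\CCCC(=O)OC)O[Si](c1ccccc1)(c1ccccc1)C(C)(C)C
F3 | step 20 | 10,11-epoxide of F2 (cis to O9 and O12) | CCCCCC#CC[C@@]1(O)[C@@H]2O[C@@H]2[C@H](O)[C@@H]1[C@H](/C=C\CCCC(=O)OC)O[Si](c1ccccc1)(c1ccccc1)C(C)(C)C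
F4 | step 20 | 14Z alkene from F3 | CCCCC/C=C\C[C@@]1(O)[C@@H]2O[C@@H]2[C@H](O)[C@@H]1[C@H](/C=C\CCCC(=O)OC)O[Si](c1ccccc1)(c1ccccc1)C(C)(C)C
F5 | step 20 | 9-ketone from F4 (epoxy ketone, 7-O-TBDPS) | CCCCC/C=C\C[C@@]1(O)[C@@H]2O[C@@H]2C(=O)[C@@H]1[C@H](/C=C\CCCC(=O)OC)O[Si](c1ccccc1)(c1ccccc1)C(C)(C)C
F6 | step 20 | 7-O-(tert-butyldiphenylsilyl)-7-deacetylpunaglandin 8 | CCCCC/C=C\C[C@@]1(O)C=C(Cl)C(=O)[C@@H]1[C@H](/C=C\CCCC(=O)OC)O[Si](c1ccccc1)(c1ccccc1)C(C)(C)C
F7 | step 20 | 7-deacetylpunaglandin 8 | CCCCC/C=C\C[C@@]1(O)C=C(Cl)C(=O)[C@@H]1[C@H](/C=C\CCCC(=O)OC)O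
F8 | step 13 | 3-O-triethylsilyl ether of lactone 17 | CCCCCC#CC[C@@]1(OC(=O)[C@@H]2O[Si](CC)(CC)CC)C=C[C@H](O[Si](C)(C)C(C)(C)C)[C@@H]12
F9 | step 13 | lactol from F8 (anomeric mixture) | CCCCCC#CC[C@@]1(OC(O)[C@@H]2O[Si](CC)(CC)CC)C=C[C@H](O[Si](C)(C)C(C)(C)C)[C@@H]12
F10 | step 13 | 7-O-triethylsilyl ether of acid 21 | CCCCCC#CC[C@@]1(O)C=C[C@H](O[Si](C)(C)C(C)(C)C)[C@@H]1[C@H](/C=C\CCCC(=O)O)O[Si](CC)(CC)CC
F11 | step 13 | 7-O-triethylsilyl ether of ester 22 | CCCCCC#CC[C@@]1(O)C=C[C@H](O[Si](C)(C)C(C)(C)C)[C@@H]1[C@H](/C=C\CCCC(=O)OC)O[Si](CC)(CC)CC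
F12 | step 7 | (1R,4S)-4-[(tert-butyldimethylsilyl)oxy]-2-(oct-2-yn-1-yl)cyclopent-2-en-1-yl acetate | CCCCCC#CCC1=C[C@@H](O[Si](C)(C)C(C)(C)C)C[C@H]1OC(C)=O
F13 | step 7 | trimethylsilyl ketene acetal of F12 | CCCCCC#CCC1=C[C@@H](O[Si](C)(C)C(C)(C)C)C[C@H]1OC(=C)O[Si](C)(C)C
F14 | step 7 | trimethylsilyl ester of acid 14 | CCCCCC#CCC1=CC[C@H](O[Si](C)(C)C(C)(C)C)[C@@H]1CC(=O)O[Si](C)(C)C
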